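**Strategy.** The route rests on disconnecting the C2–O bond of the syringate ester. The C2–O–C(=O)–ring C unit, which sits between carbinol C1 (ring A) and methylene C3 (ring B), is traced back to a C2–C(=O)–ring C aryl ketone. A Baeyer–Villiger oxidation inserts oxygen between C2 and the carbonyl with retention, so the C2–O and O–acyl bonds form together and the ester lands on O2 without any diol differentiation. The substrate is the silylated (1R,2R) syn aldol of an acetylated dihydrochalcone-type ketone with 4-acetoxy-2-methoxybenzaldehyde. Bromine holds the prenyl position so that no alkene meets the peracid.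

Key step: step 7

Numbering used: C1 = carbinol carbon on ring A (2-methoxy-4-oxygenated phenyl), C2 = ester-bearing carbon, C3 = CH2 on ring B (4-oxygenated phenyl, bromine then prenyl at its position 3), ring C = 3,5-dimethoxy-4-oxygenated benzoyl ring.

Remark on configuration: the target is (1S,2R), erythro. The ketone with the same spatial arrangement is (1R,2R), because ring A outranks C2 while C2 bears carbon instead of oxygen. This is the syn aldol formed on the Re face of the aldehyde.

Assumption: (Z)-enol borinates with (−)-isopinocampheyl ligands are taken to attack the aldehyde Si face, so the (+)-reagent (from (−)-α-pinene) is specified for Re-face attack. If a test aldol showed the opposite sense, the antipodal reagent would be used with nothing else changed.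

**Step 1**
Reactants: 1 acetosyringone; 2 3-bromo-4-hydroxybenzaldehyde
Product: 3 (E)-3-(3-bromo-4-hydroxyphenyl)-1-(4-hydroxy-3,5-dimethoxyphenyl)prop-2-en-1-one
Conditions: HCl (1.25 M in EtOH), rt
Reagents that add atoms: none
Why: Acid-mediated Claisen–Schmidt condensation, in which the ketone enol adds to the protonated aldehyde and the aldol dehydrates to the (E)-enone, chosen because both partners carry free para-phenols that base would deactivate as phenoxides.

**Step 2**
Reactants: 3 chalcone diphenol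
Product: 4 4-[(E)-3-(4-acetoxy-3-bromophenyl)prop-2-enoyl]-2,6-dimethoxyphenyl acetate
Conditions: Ac2O, pyridine, DMAP (cat.), CH2Cl2, rt
Reagents that add atoms: acetic anhydride, CC(=O)OC(C)=O
Why: DMAP-catalysed O-acetylation caps both phenols (the hindered syringyl one included) as non-acidic, electron-withdrawing esters that suit the boron aldol and the later peracid step.

**Step 3**
Reactants: 4 chalcone diacetate
Product: 5 3-(4-acetoxy-3-bromophenyl)-1-(4-acetoxy-3,5-dimethoxyphenyl)propan-1-one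
Conditions: H2 (1 atm), RhCl(PPh3)3 (5 mol %), toluene/THF, 40 °C
Reagents that add atoms: none
Why: Homogeneous hydrogenation with RhCl(PPh3)3 should saturate the disubstituted enone C=C without cleaving the aryl bromide or reducing the ketone or the aryl acetates.

**Step 4**
Reactants: 6 4-hydroxy-2-methoxybenzaldehyde
Product: 7 4-formyl-3-methoxyphenyl acetate
Conditions: Ac2O, pyridine, DMAP (cat.), CH2Cl2, 0 °C to rt
Reagents that add atoms: acetic anhydride, CC(=O)OC(C)=O
Why: Straightforward phenol acetylation, giving ring A the same protecting group as rings B and C.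

**Step 5**
Reactants: 5 dihydrochalcone-type ketone; 7 4-formyl-3-methoxyphenyl acetate
Product: 10 (2R,3R)-2-(4-acetoxy-3-bromobenzyl)-1-(4-acetoxy-3,5-dimethoxyphenyl)-3-(4-acetoxy-2-methoxyphenyl)-3-hydroxypropan-1-one (syn aldol; C1 R, C2 R), via enol diisopinocampheylborinate 8 (not isolated), via diisopinocampheylboron aldolate 9 (not isolated)
Conditions: (+)-Ipc2BH, TfOH, hexane, rt; then 5, i-Pr2NEt, CH2Cl2, −78 °C; then 7, −78 to −20 °C; MeOH, pH 7 buffer (no H2O2)
Reagents that add atoms: none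
Why: Reagent-controlled boron aldol reaction in which the ketone, enolisable only toward C2, gives the (Z)-enol borinate, which adds through a chair (Zimmerman–Traxler) transition state to set the syn C1/C2 relationship while the (+)-isopinocampheyl ligands direct attack to the aldehyde Re face, fixing C1 and C2 as R,R; the peroxide-free work-up spares the aryl acetates.

**Step 6**
Reactants: 10 syn aldol
Product: 11 (2R,3R)-2-(4-acetoxy-3-bromobenzyl)-1-(4-acetoxy-3,5-dimethoxyphenyl)-3-(4-acetoxy-2-methoxyphenyl)-3-(tert-butyldimethylsilyloxy)propan-1-one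
Conditions: TBSOTf, 2,6-lutidine, CH2Cl2, −78 to 0 °C
Reagents that add atoms: tert-butyldimethylsilyl triflate, CC(C)(C)[Si](C)(C)OS(=O)(=O)C(F)(F)F
Why: Low-temperature silylation with the silyl triflate and a hindered base protects the congested aldol hydroxyl without retro-aldol cleavage or epimerisation at C2.

**Step 7**
Reactants: 11 silylated syn-aldol aryl ketone
Product: 12 (1S,2R)-1-(4-acetoxy-2-methoxyphenyl)-3-(4-acetoxy-3-bromophenyl)-1-(tert-butyldimethylsilyloxy)propan-2-yl 4-acetoxy-3,5-dimethoxybenzoate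
Conditions: mCPBA (3 equiv), Na2HPO4, CH2Cl2, 0 °C to rt (to 40 °C if slow), dark
Reagents that add atoms: 3-chloroperbenzoic acid, OOC(=O)c1cccc(Cl)c1
Why: Baeyer–Villiger oxidation: the peracid adds to the ketone carbonyl to give the tetrahedral peroxy (Criegee) adduct, and the group antiperiplanar to the breaking O–O bond shifts from carbon to oxygen as 3-chlorobenzoate leaves. The closest known reaction type is the Baeyer–Villiger oxidation of aryl sec-alkyl ketones to sec-alkyl benzoates and of silylated aldol ketones to 1,2-diol monoesters; no ring is closed. No new stereocentre is formed, since C2 migrates with retention, so the (1R,2R) syn aldol should become the (1S,2R) erythro monoester (the C1 descriptor changes through priorities only). The step needs C2 to migrate in preference to ring C: ring C has inductively withdrawing methoxy groups meta to the migrating carbon and a para acetoxy group twisted out of conjugation by its two ortho methoxy neighbours, so it should stabilise positive charge poorly, whereas C2 is a secondary carbon whose β-oxygen is a weakly withdrawing silyl ether. The buffer protects the silyl ether and acetates from acid, and with bromine standing in for the prenyl group the ketone is the only site open to the peracid.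

**Step 8**
Reactants: 13 prenyl bromide
Product: 14 prenylzinc bromide (THF solution, titrated, used directly)
Conditions: Zn dust, LiCl, THF, 0 °C to rt
Reagents that add atoms: zinc, [Zn]
Why: Oxidative insertion of LiCl-activated zinc into the allylic C–Br bond gives the allylic zinc halide under conditions that limit Wurtz coupling.

**Step 9**
Reactants: 12 aryl bromide ester; 14 prenylzinc bromide
Product: 15 (1S,2R)-1-(4-acetoxy-2-methoxyphenyl)-3-[4-acetoxy-3-(3-methylbut-2-enyl)phenyl]-1-(tert-butyldimethylsilyloxy)propan-2-yl 4-acetoxy-3,5-dimethoxybenzoate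
Conditions: Pd(OAc)2 (2 mol %), CPhos (4 mol %), THF, rt
Reagents that add atoms: none
Why: Negishi coupling in which the aryl bromide adds oxidatively to zerovalent palladium, the prenyl group is transferred from zinc, and fast reductive elimination at the unsubstituted allyl terminus of the CPhos complex should give the linear prenyl arene, the hindered C2 benzoate being inert to the mild zinc reagent.

**Step 10**
Reactants: 15 prenylated triacetate
Product: 16 (1S,2R)-1-(tert-butyldimethylsilyloxy)-1-(4-hydroxy-2-methoxyphenyl)-3-[4-hydroxy-3-(3-methylbut-2-enyl)phenyl]propan-2-yl 4-hydroxy-3,5-dimethoxybenzoate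
Conditions: N2H4·H2O (4 equiv), THF/MeOH, 0 °C, under Ar
Reagents that add atoms: none
Why: Chemoselective hydrazinolysis cleaves the three aryl acetates (phenoxide leaving groups) much faster than the hindered secondary alkyl benzoate, and with O1 still silylated the C2 ester cannot migrate.

**Step 11**
Reactants: 16 silylated triphenol
Product: 17 eryvarinol B, (1S,2R)-1-hydroxy-1-(4-hydroxy-2-methoxyphenyl)-3-[4-hydroxy-3-(3-methylbut-2-enyl)phenyl]propan-2-yl 4-hydroxy-3,5-dimethoxybenzoate
Conditions: HF·pyridine, pyridine, THF, 0 °C to rt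
Reagents that add atoms: none
Why: Fluoride-mediated desilylation in a pyridine-buffered, non-basic medium should free the C1 hydroxyl without O2-to-O1 acyl migration, without ionising the para-hydroxybenzylic carbinol and without acid cyclisation of the ortho-prenylphenol to a chroman.

**Compound list**

1 | acetosyringone | CC(=O)c1cc(OC)c(O)c(OC)c1 | starting material
2 | 3-bromo-4-hydroxybenzaldehyde | O=Cc1ccc(O)c(Br)c1 | starting material
3 | (E)-3-(3-bromo-4-hydroxyphenyl)-1-(4-hydroxy-3,5-dimethoxyphenyl)prop-2-en-1-one | COc1cc(cc(OC)c1O)C(=O)/C=C/c1ccc(O)c(Br)c1 | intermediate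
4 | 4-[(E)-3-(4-acetoxy-3-bromophenyl)prop-2-enoyl]-2,6-dimethoxyphenyl acetate | COc1cc(cc(OC)c1OC(C)=O)C(=O)/C=C/c1ccc(OC(C)=O)c(Br)c1 | intermediate
5 | 3-(4-acetoxy-3-bromophenyl)-1-(4-acetoxy-3,5-dimethoxyphenyl)propan-1-one | COc1cc(cc(OC)c1OC(C)=O)C(=O)CCc1ccc(OC(C)=O)c(Br)c1 | intermediate
6 | 4-hydroxy-2-methoxybenzaldehyde | COc1cc(O)ccc1C=O | starting material
7 | 4-formyl-3-methoxyphenyl acetate | COc1cc(OC(C)=O)ccc1C=O | intermediate
8 | (Z)-enol di[(+)-isopinocampheyl]borinate of ketone 5 | COc1cc(cc(OC)c1OC(C)=O)/C(OB([C@H]2C[C@H]3C[C@@H]([C@@H]2C)C3(C)C)[C@H]2C[C@H]3C[C@@H]([C@@H]2C)C3(C)C)=C/Cc1ccc(OC(C)=O)c(Br)c1 | intermediate (not isolated)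
9 | di[(+)-isopinocampheyl]boron aldolate of 10 (C1 R, C2 R) | COc1cc(OC(C)=O)ccc1[C@H](OB([C@H]2C[C@H]3C[C@@H]([C@@H]2C)C3(C)C)[C@H]2C[C@H]3C[C@@H]([C@@H]2C)C3(C)C)[C@@H](Cc1ccc(OC(C)=O)c(Br)c1)C(=O)c1cc(OC)c(OC(C)=O)c(OC)c1 | intermediate (not isolated)
10 | (2R,3R)-2-(4-acetoxy-3-bromobenzyl)-1-(4-acetoxy-3,5-dimethoxyphenyl)-3-(4-acetoxy-2-methoxyphenyl)-3-hydroxypropan-1-one | COc1cc(OC(C)=O)ccc1[C@H](O)[C@@H](Cc1ccc(OC(C)=O)c(Br)c1)C(=O)c1cc(OC)c(OC(C)=O)c(OC)c1 | intermediate
11 | (2R,3R)-2-(4-acetoxy-3-bromobenzyl)-1-(4-acetoxy-3,5-dimethoxyphenyl)-3-(4-acetoxy-2-methoxyphenyl)-3-(tert-butyldimethylsilyloxy)propan-1-one | COc1cc(OC(C)=O)ccc1[C@H](O[Si](C)(C)C(C)(C)C)[C@@H](Cc1ccc(OC(C)=O)c(Br)c1)C(=O)c1cc(OC)c(OC(C)=O)c(OC)c1 | intermediate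
12 | (1S,2R)-1-(4-acetoxy-2-methoxyphenyl)-3-(4-acetoxy-3-bromophenyl)-1-(tert-butyldimethylsilyloxy)propan-2-yl 4-acetoxy-3,5-dimethoxybenzoate | COc1cc(OC(C)=O)ccc1[C@H](O[Si](C)(C)C(C)(C)C)[C@@H](Cc1ccc(OC(C)=O)c(Br)c1)OC(=O)c1cc(OC)c(OC(C)=O)c(OC)c1 | intermediate
13 | prenyl bromide (1-bromo-3-methylbut-2-ene) | CC(C)=CCBr | starting material
14 | prenylzinc bromide | CC(C)=CC[Zn]Br | intermediate
15 | (1S,2R)-1-(4-acetoxy-2-methoxyphenyl)-3-[4-acetoxy-3-(3-methylbut-2-enyl)phenyl]-1-(tert-butyldimethylsilyloxy)propan-2-yl 4-acetoxy-3,5-dimethoxybenzoate | COc1cc(OC(C)=O)ccc1[C@H](O[Si](C)(C)C(C)(C)C)[C@@H](Cc1ccc(OC(C)=O)c(CC=C(C)C)c1)OC(=O)c1cc(OC)c(OC(C)=O)c(OC)c1 | intermediate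
16 | (1S,2R)-1-(tert-butyldimethylsilyloxy)-1-(4-hydroxy-2-methoxyphenyl)-3-[4-hydroxy-3-(3-methylbut-2-enyl)phenyl]propan-2-yl 4-hydroxy-3,5-dimethoxybenzoate | COc1cc(O)ccc1[C@H](O[Si](C)(C)C(C)(C)C)[C@@H](Cc1ccc(O)c(CC=C(C)C)c1)OC(=O)c1cc(OC)c(O)c(OC)c1 | intermediate
17 | eryvarinol B | COc1cc(O)ccc1[C@H](O)[C@@H](Cc1ccc(O)c(CC=C(C)C)c1)OC(=O)c1cc(OC)c(O)c(OC)c1 | target

**Step count and risks**

Total step count: 11 (ten on the skeleton plus the preparation of the zinc reagent). Longest linear sequence: 9 steps (1, 2, 3, 5, 6, 7, 9, 10, 11).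

Steps most likely to fail:

1. Step 7. Oxygen insertion may stall at the hindered carbonyl, or ring C may migrate in competition with C2, which would place the oxygen on the wrong side of the carbonyl.
Fallback (sets out from 2 and 7, comes back at 12): a sacrificial, strongly electron-poor aroyl group takes the place of ring C, and the syringate is introduced afterwards by acylating O2 while O1 is silylated. Commercial 4′-(trifluoromethyl)acetophenone is condensed with 2 under the conditions of step 1 to give the chalcone F1. Acetylation gives the acetate F2, and hydrogenation with RhCl(PPh3)3 gives the saturated ketone F3. The (+)-Ipc2BOTf aldol with 7 proceeds through the enol borinate F4 and the boron aldolate F5 to the syn aldol F6, which is silylated to the silyl ether F7. Oxidation with mCPBA, in which the 4-(trifluoromethyl)phenyl group is a very poor migrating group, gives the 4-(trifluoromethyl)benzoate F8. K2CO3 in MeOH at 0 °C removes that ester and both aryl acetates to give the silylated triol F9. Selective phenol acetylation (Ac2O, Et3N, 0 °C, no DMAP) gives the diacetate alcohol F10. Steglich esterification with commercial 4-acetoxy-3,5-dimethoxybenzoic acid (EDC·HCl, DMAP, CH2Cl2) gives 12.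

2. Step 5. Facial control by the isopinocampheyl ligands may be weak with this benzyl-substituted aryl ketone, so the syn aldol could form with insufficient enantiomeric purity.
Fallback (sets out from 5 and 7, comes back at 10): asymmetric induction is replaced by resolution. The achiral n-Bu2BOTf/i-Pr2NEt aldol (CH2Cl2, −78 to 0 °C, same peroxide-free work-up) proceeds through the dibutylboron enolate F11 and the racemic syn dibutylboron aldolate F12 to the racemic syn aldol. Preparative chromatography on a chiral stationary phase separates 10 from the enantiomeric aldol F13, which is discarded.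

3. Step 9. Prenyl transfer may be unselective (attachment through the substituted allyl terminus), or the zinc reagent may attack ester groups before coupling.
Fallback (sets out from 12, comes back at 15): the prenyl group is assembled in two stages. Stille coupling of 12 with allyltributylstannane (Pd(PPh3)4, toluene, 100 °C) gives the allyl arene F14, in which no regiochemical question arises. Cross-metathesis with excess 2-methyl-2-butene (second-generation Grubbs catalyst RuCl2(H2IMes)(PCy3)(=CHPh), CH2Cl2, 40 °C) gives 15.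

**Further compounds**

F1 | step 7 | (E)-3-(3-bromo-4-hydroxyphenyl)-1-[4-(trifluoromethyl)phenyl]prop-2-en-1-one | Oc1ccc(/C=C/C(=O)c2ccc(cc2)C(F)(F)F)cc1Br
F2 | step 7 | 2-bromo-4-[(E)-3-oxo-3-[4-(trifluoromethyl)phenyl]prop-1-enyl]phenyl acetate | CC(=O)Oc1ccc(/C=C/C(=O)c2ccc(cc2)C(F)(F)F)cc1Br
F3 | step 7 | 2-bromo-4-[3-oxo-3-[4-(trifluoromethyl)phenyl]propyl]phenyl acetate | CC(=O)Oc1ccc(CCC(=O)c2ccc(cc2)C(F)(F)F)cc1Br
F4 | step 7 | (Z)-enol di[(+)-isopinocampheyl]borinate of F3 | FC(F)(F)c1ccc(cc1)/C(OB([C@H]2C[C@H]3C[C@@H]([C@@H]2C)C3(C)C)[C@H]2C[C@H]3C[C@@H]([C@@H]2C)C3(C)C)=C/Cc1ccc(OC(C)=O)c(Br)c1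
F5 | step 7 | di[(+)-isopinocampheyl]boron aldolate of F6 | COc1cc(OC(C)=O)ccc1[C@H](OB([C@H]2C[C@H]3C[C@@H]([C@@H]2C)C3(C)C)[C@H]2C[C@H]3C[C@@H]([C@@H]2C)C3(C)C)[C@@H](Cc1ccc(OC(C)=O)c(Br)c1)C(=O)c1ccc(cc1)C(F)(F)F
F6 | step 7 | (2R,3R)-2-(4-acetoxy-3-bromobenzyl)-3-(4-acetoxy-2-methoxyphenyl)-3-hydroxy-1-[4-(trifluoromethyl)phenyl]propan-1-one | COc1cc(OC(C)=O)ccc1[C@H](O)[C@@H](Cc1ccc(OC(C)=O)c(Br)c1)C(=O)c1ccc(cc1)C(F)(F)F
F7 | step 7 | tert-butyldimethylsilyl ether of F6 | COc1cc(OC(C)=O)ccc1[C@H](O[Si](C)(C)C(C)(C)C)[C@@H](Cc1ccc(OC(C)=O)c(Br)c1)C(=O)c1ccc(cc1)C(F)(F)F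
F8 | step 7 | (1S,2R)-1-(4-acetoxy-2-methoxyphenyl)-3-(4-acetoxy-3-bromophenyl)-1-(tert-butyldimethylsilyloxy)propan-2-yl 4-(trifluoromethyl)benzoate | COc1cc(OC(C)=O)ccc1[C@H](O[Si](C)(C)C(C)(C)C)[C@@H](Cc1ccc(OC(C)=O)c(Br)c1)OC(=O)c1ccc(cc1)C(F)(F)F
F9 | step 7 | (1S,2R)-3-(3-bromo-4-hydroxyphenyl)-1-(tert-butyldimethylsilyloxy)-1-(4-hydroxy-2-methoxyphenyl)propan-2-ol | COc1cc(O)ccc1[C@H](O[Si](C)(C)C(C)(C)C)[C@@H](Cc1ccc(O)c(Br)c1)O
F10 | step 7 | (1S,2R)-1-(4-acetoxy-2-methoxyphenyl)-3-(4-acetoxy-3-bromophenyl)-1-(tert-butyldimethylsilyloxy)propan-2-ol | COc1cc(OC(C)=O)ccc1[C@H](O[Si](C)(C)C(C)(C)C)[C@@H](Cc1ccc(OC(C)=O)c(Br)c1)O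
F11 | step 5 | (Z)-dibutylboron enolate of ketone 5 | COc1cc(cc(OC)c1OC(C)=O)/C(OB(CCCC)CCCC)=C/Cc1ccc(OC(C)=O)c(Br)c1
F12 | step 5 | racemic syn dibutylboron aldolate (both enantiomers) | COc1cc(OC(C)=O)ccc1[C@H](OB(CCCC)CCCC)[C@@H](Cc1ccc(OC(C)=O)c(Br)c1)C(=O)c1cc(OC)c(OC(C)=O)c(OC)c1.COc1cc(OC(C)=O)ccc1[C@@H](OB(CCCC)CCCC)[C@H](Cc1ccc(OC(C)=O)c(Br)c1)C(=O)c1cc(OC)c(OC(C)=O)c(OC)c1
F13 | step 5 | (2S,3S)-enantiomer of aldol 10 | COc1cc(OC(C)=O)ccc1[C@@H](O)[C@H](Cc1ccc(OC(C)=O)c(Br)c1)C(=O)c1cc(OC)c(OC(C)=O)c(OC)c1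
F14 | step 9 | (1S,2R)-1-(4-acetoxy-2-methoxyphenyl)-3-(4-acetoxy-3-allylphenyl)-1-(tert-butyldimethylsilyloxy)propan-2-yl 4-acetoxy-3,5-dimethoxybenzoate | COc1cc(OC(C)=O)ccc1[C@H](O[Si](C)(C)C(C)(C)C)[C@@H](Cc1ccc(OC(C)=O)c(CC=C)c1)OC(=O)c1cc(OC)c(OC(C)=O)c(OC)c1
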